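**Retrosynthetic overview**

- The ten-membered ring is opened at C2–C3: Nozaki–Hiyama–Kishi closure of an (E)-alkenyl iodide onto a C3 (Z)-enal, followed by C3 oxidation and silyl removal; the O8 ester is installed just before.
- The α-methylene-γ-butyrolactone is disconnected at O–C6 and C11–C7 in one palladium-catalysed [3+2] heteroannulation of 2-bromoacrylic acid onto a C4=C5–C6=C7 diene.
- Enabling feature: C6 is allylic to the C4=C5 double bond. Removing the lactone leaves a (4Z,6Z)-1,3-diene whose C7 terminus accepts C11 and whose C4–C5–C6 allyl unit accepts the carboxylate oxygen at C6. The diene is locked in a temporary seven-membered 2,7-dihydrooxepine ring (C3 as acetal carbon bonded to O8), in which the C8 stereocentre next to C7 relays both new centres.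
- The oxepine derives from a (Z,Z)-dienediol (Sonogashira coupling, semi-reduction, oxidative lactonization, reductive silylation); C8 comes from a catalytic asymmetric methallylation and C10 from a chelation-controlled Grignard addition.
- Ring order: temporary oxepine (steps 9–11), γ-lactone (step 12), oxepine opened (step 13), ten-membered carbocycle (step 16).

Key step: step 12

Remark: atoms are cited by germacrane numbering of the target (ring C1–C10 with the ketone at C3, methyl-bearing C4, lactone O-bearing C6, C7, ester-bearing C8, carbinol C10; lactone carbons C11–C13). The target as drawn is the cis-fused lactone (6S,7R,8R,10R; S in the ester), and temporary acetal or carbinol centres at C3 are carried as epimer mixtures.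

**Route**

Step 1
Reactants: 1 3-(trimethylsilyl)prop-2-ynal; 2 tributyl(2-methylprop-2-en-1-yl)stannane
Product: 3 (R)-5-methyl-1-(trimethylsilyl)hex-5-en-1-yn-3-ol
Conditions: Ti(OiPr)4 (10 mol%), (R)-BINOL (20 mol%), 4 Å molecular sieves, CH2Cl2, −20 °C; aq. NaHCO3
Reagents that add atoms: none
Why: Keck asymmetric allylation, in which the (R)-BINOL–titanium Lewis acid should deliver the methallyl group to one aldehyde face and set C8 as R by catalyst control.

Step 2
Reactants: 3 (R)-5-methyl-1-(trimethylsilyl)hex-5-en-1-yn-3-ol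
Product: 5 (R)-4-hydroxy-6-(trimethylsilyl)hex-5-yn-2-one, via triol 4 (not isolated)
Conditions: OsO4 (2 mol%), NaIO4 (4 equiv), 2,6-lutidine, dioxane/H2O (3:1), rt
Reagents that add atoms: osmium tetroxide, O=[Os](=O)(=O)=O (catalytic, delivers the oxygen); sodium periodate, [Na+].[O-]I(=O)(=O)=O (reoxidant and cleaving agent)
Why: Lemieux–Johnson oxidative cleavage, in which OsO4 should dihydroxylate the 1,1-disubstituted alkene in preference to the silylalkyne and periodate cleaves the diol to the methyl ketone without touching C8.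

Step 3
Reactants: 6 (E)-(2-bromoethenyl)trimethylsilane
Product: 7 (E)-[2-(trimethylsilyl)ethenyl]magnesium bromide (THF solution, used directly)
Conditions: Mg turnings, THF, 25 → 45 °C
Reagents that add atoms: magnesium, [Mg]
Why: Grignard formation by magnesium insertion into the alkenyl bromide, which should proceed with retention of the E geometry.

Step 4
Reactants: 5 (R)-4-hydroxy-6-(trimethylsilyl)hex-5-yn-2-one; 7 (E)-[2-(trimethylsilyl)ethenyl]magnesium bromide
Product: 8 (3R,5R,E)-3-methyl-1,7-bis(trimethylsilyl)hept-1-en-6-yne-3,5-diol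
Conditions: 7 (3.0 equiv), THF/CH2Cl2, −78 → −40 °C; aq. NH4Cl
Reagents that add atoms: none
Why: Chelation-controlled Grignard addition (Cram chelation model), in which the first equivalent forms the magnesium alkoxide at O8, this chelates the ketone in a six-membered ring, and the alkenyl group should add to the face opposite the alkynyl substituent to set C10 as the 1,3-anti diol.

Step 5
Reactants: 8 (3R,5R,E)-3-methyl-1,7-bis(trimethylsilyl)hept-1-en-6-yne-3,5-diol
Product: 9 (3R,5R,E)-3-methyl-1-(trimethylsilyl)hept-1-en-6-yne-3,5-diol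
Conditions: K2CO3 (0.2 equiv), MeOH, 0 °C → rt
Reagents that add atoms: none
Why: Base-mediated methanolysis should cleave the alkynyl C–Si bond selectively, the alkenyl C–Si bond being inert to K2CO3/MeOH.

Step 6
Reactants: 10 prop-2-yn-1-ol
Product: 12 (Z)-3-iodo-2-methylprop-2-en-1-ol, via magnesacycle 11 (not isolated)
Conditions: MeMgBr (2.5 equiv), CuI (10 mol%), THF/Et2O, −10 °C → rt; then I2, −78 → 0 °C; aq. NH4Cl
Reagents that add atoms: methylmagnesium bromide, C[Mg]Br; iodine, II
Why: Copper-catalysed, alkoxide-directed anti-carbomagnesiation of the propargylic alcohol places methyl on the internal carbon, and iodinolysis of the alkenyl–magnesium bond with retention should give the Z iodide.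

Step 7
Reactants: 9 (3R,5R,E)-3-methyl-1-(trimethylsilyl)hept-1-en-6-yne-3,5-diol; 12 (Z)-3-iodo-2-methylprop-2-en-1-ol
Product: 13 (2Z,6R,8R,9E)-2,8-dimethyl-10-(trimethylsilyl)deca-2,9-dien-4-yne-1,6,8-triol
Conditions: PdCl2(PPh3)2 (3 mol%), CuI (6 mol%), i-Pr2NH, THF, rt
Reagents that add atoms: none
Why: Sonogashira coupling of the terminal alkyne with the alkenyl iodide, which should retain the Z geometry and tolerate the free hydroxyl groups and the alkenylsilane.

Step 8
Reactants: 13 (2Z,6R,8R,9E)-2,8-dimethyl-10-(trimethylsilyl)deca-2,9-dien-4-yne-1,6,8-triol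
Product: 14 (2Z,4Z,6R,8R,9E)-2,8-dimethyl-10-(trimethylsilyl)deca-2,4,9-triene-1,6,8-triol
Conditions: Zn dust activated with Cu(OAc)2 and AgNO3, MeOH/H2O (1:1), 45 °C
Reagents that add atoms: none
Why: Zinc-mediated cis-semi-reduction of a conjugated enyne, which should stop at the alkene and give the (Z,Z)-diene without touching the alkenylsilane.

Step 9
Reactants: 14 (2Z,4Z,6R,8R,9E)-2,8-dimethyl-10-(trimethylsilyl)deca-2,4,9-triene-1,6,8-triol
Product: 17 (R)-7-[(R,E)-2-hydroxy-2-methyl-4-(trimethylsilyl)but-3-en-1-yl]-3-methyloxepin-2(7H)-one, via dienal 15 (not isolated), via lactol 16 (not isolated)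
Conditions: TEMPO (20 mol%), PhI(OAc)2 (2.4 equiv), CH2Cl2, rt
Reagents that add atoms: none
Why: Oxoammonium (TEMPO) oxidative lactonization, in which the primary allylic alcohol is oxidised selectively, the (Z,Z)-dienal should be captured by O8–H as the seven-membered lactol, and this is oxidised on to the lactone while the tertiary alcohol stays inert.

Step 10
Reactants: 17 (R)-7-[(R,E)-2-hydroxy-2-methyl-4-(trimethylsilyl)but-3-en-1-yl]-3-methyloxepin-2(7H)-one
Product: 18 (R)-3-methyl-7-[(R,E)-2-methyl-2-(triethylsilyloxy)-4-(trimethylsilyl)but-3-en-1-yl]oxepin-2(7H)-one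
Conditions: TESOTf, 2,6-lutidine, CH2Cl2, −78 → 0 °C
Reagents that add atoms: triethylsilyl trifluoromethanesulfonate, CC[Si](CC)(CC)OS(=O)(=O)C(F)(F)F
Why: Silylation of the tertiary alcohol with a silyl triflate, needed so that O10 cannot later form a bicyclic acetal with the C3 aldehyde.

Step 11
Reactants: 18 (R)-3-methyl-7-[(R,E)-2-methyl-2-(triethylsilyloxy)-4-(trimethylsilyl)but-3-en-1-yl]oxepin-2(7H)-one
Product: 20 (7R)-2-(tert-butyldimethylsilyloxy)-3-methyl-7-[(R,E)-2-methyl-2-(triethylsilyloxy)-4-(trimethylsilyl)but-3-en-1-yl]-2,7-dihydrooxepine (both C2 epimers), via aluminium hemiacetal 19 (not isolated)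
Conditions: i-Bu2AlH (1.1 equiv), CH2Cl2, −78 °C; then pyridine, TBSOTf, −78 → −20 °C; aq. NaHCO3
Reagents that add atoms: tert-butyldimethylsilyl trifluoromethanesulfonate, CC(C)(C)[Si](C)(C)OS(=O)(=O)C(F)(F)F
Why: Reductive silylation of a lactone, in which 1,2-reduction at −78 °C gives a stable tetrahedral aluminium hemiacetal that is trapped in situ as the cyclic silyl acetal, bringing C3 to the aldehyde level while the ring stays closed.

Step 12
Reactants: 20 (7R)-2-(tert-butyldimethylsilyloxy)-3-methyl-7-[(R,E)-2-methyl-2-(triethylsilyloxy)-4-(trimethylsilyl)but-3-en-1-yl]-2,7-dihydrooxepine; 21 2-bromoprop-2-enoic acid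
Product: 22 cis-fused α-methylene-γ-butyrolactone on the oxepine acetal (O on C6 and C11 on C7; 6S,7R,8R,10R; C3 epimers)
Conditions: Pd(OAc)2 (5 mol%), K2CO3 (2.5 equiv), n-Bu4NCl (1 equiv), DMF, 60 °C, slow addition of 21
Reagents that add atoms: none
Why: Oxidative addition of the C–Br bond of potassium 2-bromoacrylate to zerovalent palladium (formed from Pd(OAc)2) gives a 1-carboxylatovinylpalladium bromide that adds syn across C6=C7 with C11 going to C7, and the resulting π-allylpalladium over C6–C5–C4 is captured at C6 by its own palladium-bound carboxylate (C–O reductive elimination), returning zerovalent palladium. The closest known reaction type is the Larock heteroannulation of cyclic 1,3-dienes by aryl or vinylic halides that carry a carboxylic acid or hydroxyl group. The γ-lactone closes in the 5-exo sense on the allyl terminus C6 through a six-membered oxapalladacycle, the alternative closure at the fully substituted C4 being a disfavoured seven-membered mode. C7 is set in the carbopalladation, which should take the diene face anti to the C9 side chain on the adjacent C8 stereocentre, and C6 follows on the same face because oxygen is delivered from palladium syn to the new C–C bond and a trans fusion cannot be spanned on the seven-membered ring, so the lactone is cis-fused. The step needs regioselectivity (C7 over C4, secured by the methyl group and acetal flanking C4), facial selectivity (secured by C8), retention of the C4=C5 Z geometry (locked by the ring) and chemoselectivity for the diene over the hindered, unconjugated alkenylsilane. The temperature is held at 60 °C to avoid 1,5-hydrogen shifts of the cyclic diene.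

Step 13
Reactants: 22 cis-fused α-methylene-γ-butyrolactone on the oxepine acetal
Product: 24 (Z)-3-{(2S,3R)-3-[(1R,3R,4E)-1-hydroxy-3-methyl-3-(triethylsilyloxy)-5-(trimethylsilyl)pent-4-en-1-yl]-4-methylidene-5-oxooxolan-2-yl}-2-methylprop-2-enal, via lactol 23 (not isolated)
Conditions: AcOH/THF/H2O (3:1:1), 0 °C → rt
Reagents that add atoms: water, O
Why: Mild acid hydrolysis of the anomeric silyl ether, after which the seven-membered lactol should open to the conjugated (Z)-enal and free O8–H while the tertiary triethylsilyl ether survives.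

Step 14
Reactants: 24 hydroxy enal; 25 (S)-2-methylbutanoic anhydride
Product: 26 the O8 (S)-2-methylbutanoate of 24
Conditions: 25 (2 equiv), pyridine, DMAP (10 mol%), CH2Cl2, −20 → 0 °C
Reagents that add atoms: none
Why: DMAP-catalysed acyl transfer to the secondary alcohol, with the ester stereocentre bought with the anhydride, and done at once so that free O8–H cannot translactonize onto C12.

Step 15
Reactants: 26 the O8 (S)-2-methylbutanoate of 24
Product: 27 the corresponding (E)-alkenyl iodide (I in place of SiMe3 at C2)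
Conditions: NIS (1.3 equiv), 2,6-lutidine (0.5 equiv), (CF3)2CHOH, 0 °C
Reagents that add atoms: N-iodosuccinimide, O=C1CCC(=O)N1I
Why: Electrophilic ipso-iododesilylation of the alkenylsilane through a β-silyl cation, which should retain the E geometry and leave the electron-poor enal and methylene lactone alkenes untouched.

Step 16
Reactants: 27 (E)-alkenyl iodide
Product: 29 ten-membered allylic alcohol (C3–OH epimers; 10-O-triethylsilyl; 6S,7R,8R,10R), via alkenylchromium 28 (not isolated)
Conditions: CrCl2 (8 equiv), NiCl2 (5 mol%), DMSO/THF (3:1), 2 mM, rt; aqueous work-up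
Reagents that add atoms: none
Why: Nozaki–Hiyama–Kishi macrocyclization, in which nickel-catalysed activation of the C–I bond and transmetalation give a trivalent alkenylchromium that adds chemoselectively 1,2 to the aldehyde, closing C2–C3 with retention of the E alkene in a chain pre-folded by the cis-lactone and the Z alkene.

Step 17
Reactants: 29 ten-membered allylic alcohol
Product: 30 10-O-triethylsilyl ether of the target
Conditions: Dess–Martin periodinane, CH2Cl2, 0 °C → rt
Reagents that add atoms: none
Why: Dess–Martin oxidation of the bis-allylic alcohol to the cross-conjugated dienone, which also removes the C3 epimer mixture.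

Step 18
Reactants: 30 10-O-triethylsilyl ether of the target
Product: 31 target CNP0315499.4
Conditions: HF·pyridine, pyridine, THF, 0 °C → rt
Reagents that add atoms: none
Why: Buffered fluoride cleavage of the tertiary triethylsilyl ether, which should leave the dienone, ester and methylene lactone intact.

**Compound list**

1 | 3-(trimethylsilyl)prop-2-ynal | O=CC#C[Si](C)(C)C | starting material
2 | tributyl(2-methylprop-2-en-1-yl)stannane | C=C(C)C[Sn](CCCC)(CCCC)CCCC | starting material
3 | (R)-5-methyl-1-(trimethylsilyl)hex-5-en-1-yn-3-ol | C=C(C)C[C@@H](O)C#C[Si](C)(C)C | intermediate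
4 | (4R)-2-methyl-6-(trimethylsilyl)hex-5-yne-1,2,4-triol (C2 epimers) | CC(O)(CO)C[C@@H](O)C#C[Si](C)(C)C | intermediate
5 | (R)-4-hydroxy-6-(trimethylsilyl)hex-5-yn-2-one | CC(=O)C[C@@H](O)C#C[Si](C)(C)C | intermediate
6 | (E)-(2-bromoethenyl)trimethylsilane | C[Si](C)(C)/C=C/Br | starting material
7 | (E)-[2-(trimethylsilyl)ethenyl]magnesium bromide | C[Si](C)(C)/C=C/[Mg]Br | intermediate
8 | (3R,5R,E)-3-methyl-1,7-bis(trimethylsilyl)hept-1-en-6-yne-3,5-diol | C[Si](C)(C)/C=C/[C@](C)(O)C[C@@H](O)C#C[Si](C)(C)C | intermediate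
9 | (3R,5R,E)-3-methyl-1-(trimethylsilyl)hept-1-en-6-yne-3,5-diol | C[Si](C)(C)/C=C/[C@](C)(O)C[C@@H](O)C#C | intermediate
10 | prop-2-yn-1-ol | C#CCO | starting material
11 | 4-methyl-2,5-dihydro-1,2-oxamagnesole (cyclic alkenylmagnesium alkoxide) | CC1=C[Mg]OC1 | intermediate
12 | (Z)-3-iodo-2-methylprop-2-en-1-ol | I/C=C(/C)CO | intermediate
13 | (2Z,6R,8R,9E)-2,8-dimethyl-10-(trimethylsilyl)deca-2,9-dien-4-yne-1,6,8-triol | C[Si](C)(C)/C=C/[C@](C)(O)C[C@@H](O)C#C/C=C(/C)CO | intermediate
14 | (2Z,4Z,6R,8R,9E)-2,8-dimethyl-10-(trimethylsilyl)deca-2,4,9-triene-1,6,8-triol | C[Si](C)(C)/C=C/[C@](C)(O)C[C@@H](O)/C=C\C=C(\C)CO | intermediate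
15 | (2Z,4Z,6R,8R,9E)-6,8-dihydroxy-2,8-dimethyl-10-(trimethylsilyl)deca-2,4,9-trienal | C[Si](C)(C)/C=C/[C@](C)(O)C[C@@H](O)/C=C\C=C(\C)C=O | intermediate
16 | (7R)-7-[(R,E)-2-hydroxy-2-methyl-4-(trimethylsilyl)but-3-en-1-yl]-3-methyl-2,7-dihydrooxepin-2-ol (C2 epimers) | C[Si](C)(C)/C=C/[C@](C)(O)C[C@H]1OC(O)C(C)=CC=C1 | intermediate
17 | (R)-7-[(R,E)-2-hydroxy-2-methyl-4-(trimethylsilyl)but-3-en-1-yl]-3-methyloxepin-2(7H)-one | C[Si](C)(C)/C=C/[C@](C)(O)C[C@H]1OC(=O)C(C)=CC=C1 | intermediate
18 | (R)-3-methyl-7-[(R,E)-2-methyl-2-(triethylsilyloxy)-4-(trimethylsilyl)but-3-en-1-yl]oxepin-2(7H)-one | C[Si](C)(C)/C=C/[C@](C)(O[Si](CC)(CC)CC)C[C@H]1OC(=O)C(C)=CC=C1 | intermediate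
19 | diisobutylaluminium hemiacetal of 18 (C2 epimers) | C[Si](C)(C)/C=C/[C@](C)(O[Si](CC)(CC)CC)C[C@H]1OC(O[Al](CC(C)C)CC(C)C)C(C)=CC=C1 | intermediate
20 | (7R)-2-(tert-butyldimethylsilyloxy)-3-methyl-7-[(R,E)-2-methyl-2-(triethylsilyloxy)-4-(trimethylsilyl)but-3-en-1-yl]-2,7-dihydrooxepine (C2 epimers) | C[Si](C)(C)/C=C/[C@](C)(O[Si](CC)(CC)CC)C[C@H]1OC(O[Si](C)(C)C(C)(C)C)C(C)=CC=C1 | intermediate
21 | 2-bromoprop-2-enoic acid | C=C(Br)C(=O)O | starting material
22 | cis-fused α-methylene-γ-butyrolactone on the oxepine silyl acetal (6S,7R,8R,10R; C3 epimers) | C[Si](C)(C)/C=C/[C@](C)(O[Si](CC)(CC)CC)C[C@H]1OC(O[Si](C)(C)C(C)(C)C)C(C)=C[C@@H]2OC(=O)C(=C)[C@H]12 | intermediate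
23 | lactol of 22 (OH in place of OSi-t-BuMe2; C3 epimers) | C[Si](C)(C)/C=C/[C@](C)(O[Si](CC)(CC)CC)C[C@H]1OC(O)C(C)=C[C@@H]2OC(=O)C(=C)[C@H]12 | intermediate
24 | (Z)-3-{(2S,3R)-3-[(1R,3R,4E)-1-hydroxy-3-methyl-3-(triethylsilyloxy)-5-(trimethylsilyl)pent-4-en-1-yl]-4-methylidene-5-oxooxolan-2-yl}-2-methylprop-2-enal | C[Si](C)(C)/C=C/[C@](C)(O[Si](CC)(CC)CC)C[C@@H](O)[C@H]1C(=C)C(=O)O[C@H]1/C=C(/C)C=O | intermediate
25 | (S)-2-methylbutanoic anhydride | CC[C@H](C)C(=O)OC(=O)[C@@H](C)CC | starting material
26 | O8 (S)-2-methylbutanoate of 24 | C[Si](C)(C)/C=C/[C@](C)(O[Si](CC)(CC)CC)C[C@@H](OC(=O)[C@@H](C)CC)[C@H]1C(=C)C(=O)O[C@H]1/C=C(/C)C=O | intermediate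
27 | (E)-alkenyl iodide from 26 (I in place of SiMe3) | I/C=C/[C@](C)(O[Si](CC)(CC)CC)C[C@@H](OC(=O)[C@@H](C)CC)[C@H]1C(=C)C(=O)O[C@H]1/C=C(/C)C=O | intermediate
28 | (E)-alkenylchromium dichloride from 27 | Cl[Cr](Cl)/C=C/[C@](C)(O[Si](CC)(CC)CC)C[C@@H](OC(=O)[C@@H](C)CC)[C@H]1C(=C)C(=O)O[C@H]1/C=C(/C)C=O | intermediate
29 | ten-membered allylic alcohol (3-hydroxy, C3 epimers; 10-O-triethylsilyl; 6S,7R,8R,10R) | C=C1C(=O)O[C@H]2/C=C(/C)C(O)/C=C/[C@](C)(O[Si](CC)(CC)CC)C[C@@H](OC(=O)[C@@H](C)CC)[C@@H]12 | intermediate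
30 | 10-O-triethylsilyl ether of the target | C=C1C(=O)O[C@H]2/C=C(/C)C(=O)/C=C/[C@](C)(O[Si](CC)(CC)CC)C[C@@H](OC(=O)[C@@H](C)CC)[C@@H]12 | intermediate
31 | CNP0315499.4 | C=C1C(=O)O[C@H]2/C=C(/C)C(=O)/C=C/[C@](C)(O)C[C@@H](OC(=O)[C@@H](C)CC)[C@@H]12 | target

**Step count and risks**

Total steps: 18. Longest linear sequence: 16 (steps 1, 2, 4, 5, 7–18).

Step 12 is the most likely to fail. The bromoacrylate could polymerise or undergo Heck-type side reactions, the π-allyl intermediate could lose a β-hydrogen, or facial discrimination on the oxepine could be poor. The fallback sets out from 20 and returns at 22 by a radical route followed by classical methylenation. Iodine-atom-transfer radical addition of iodoacetic acid (Et3B/air, rt) should place the carboxymethyl radical on C7 anti to the side chain, and NaHCO3 then closes the allylic iodide to the saturated cis-fused γ-lactone F1. Enolisation with LiN(SiMe3)2 at −78 °C and trapping with dimethylmethylideneammonium iodide gives the Mannich base F2, and quaternisation with MeI followed by NaHCO3 elimination delivers 22.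

Step 16 is the second risk. Intermolecular coupling or protodehalogenation may outrun closure of the strained ten-membered ring. The fallback sets out from 26 and returns at 29 by ring-closing metathesis. Intermolecular Nozaki–Hiyama–Kishi vinylation of the aldehyde with vinyl bromide (CrCl2, NiCl2 cat., DMSO) gives the divinyl carbinol F3. Ring-closing metathesis with the second-generation Hoveyda–Grubbs catalyst in dilute toluene then forms C1=C2, the silylated alkene acting as the second partner and being expelled as trimethyl(vinyl)silane.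

Step 9 is the third risk. The (2Z,4Z)-dienal may isomerise or undergo 6π-oxa-electrocyclisation before the lactol forms, or the secondary allylic alcohol may be over-oxidised. The fallback sets out from 13 and returns at 17, raising C3 to the acid level while the alkyne still prevents cyclisation. TEMPO/PhI(OAc)2 oxidation gives the (Z)-enynal F4. Chlorite oxidation (NaClO2, NaH2PO4, 2-methylbut-2-ene) gives the enynoic acid F5. Semi-reduction with Zn activated by Cu(OAc)2 and AgNO3 gives the (2Z,4Z)-hydroxy dienoic acid F6. Yamaguchi lactonization (2,4,6-trichlorobenzoyl chloride, Et3N, then DMAP) through the secondary hydroxyl closes the seven-membered lactone 17.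

Further compounds
F1 | step 12 | saturated cis-fused γ-lactone (22 with CH2 in place of C=CH2) | C[Si](C)(C)/C=C/[C@](C)(O[Si](CC)(CC)CC)C[C@H]1OC(O[Si](C)(C)C(C)(C)C)C(C)=C[C@@H]2OC(=O)C[C@H]12
F2 | step 12 | α-(dimethylaminomethyl) lactone (Mannich base of F1) | C[Si](C)(C)/C=C/[C@](C)(O[Si](CC)(CC)CC)C[C@H]1OC(O[Si](C)(C)C(C)(C)C)C(C)=C[C@@H]2OC(=O)C(CN(C)C)[C@H]12
F3 | step 16 | divinyl carbinol from 26 (vinyl added to the C3 aldehyde) | C[Si](C)(C)/C=C/[C@](C)(O[Si](CC)(CC)CC)C[C@@H](OC(=O)[C@@H](C)CC)[C@H]1C(=C)C(=O)O[C@H]1/C=C(/C)C(O)C=C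
F4 | step 9 | (2Z,6R,8R,9E)-6,8-dihydroxy-2,8-dimethyl-10-(trimethylsilyl)deca-2,9-dien-4-ynal | C[Si](C)(C)/C=C/[C@](C)(O)C[C@@H](O)C#C/C=C(/C)C=O
F5 | step 9 | (2Z,6R,8R,9E)-6,8-dihydroxy-2,8-dimethyl-10-(trimethylsilyl)deca-2,9-dien-4-ynoic acid | C[Si](C)(C)/C=C/[C@](C)(O)C[C@@H](O)C#C/C=C(/C)C(=O)O
F6 | step 9 | (2Z,4Z,6R,8R,9E)-6,8-dihydroxy-2,8-dimethyl-10-(trimethylsilyl)deca-2,4,9-trienoic acid | C[Si](C)(C)/C=C/[C@](C)(O)C[C@@H](O)/C=C\C=C(\C)C(=O)O
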